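A neighbour of oak with 0.096 M of partner raises the same question as the set-ups here: how soon the released group overtakes the slow route.

    substrate + partner + released group → target + 2 released group (k1 = 20 L² mol⁻² h⁻¹)
    substrate + partner → target + released group (k2 = 0.063 L mol⁻¹ h⁻¹)
    substrate + target ⇌ idle adduct, settled at all times (K3 = 25 L mol⁻¹)

| flask | substrate | partner | remark | time |
|---|---|---|---|---|
| elm | 0.20 M | 0.240 M | one stirred flow tank at steady state, fed with the mixture as stated, mean residence time 30.0 h |  |
| cedar | 0.20 M | 0.240 M | everything together in a closed stirred flask, run for 3.0 h | 3.0 h |
| oak | 0.20 M (fed, over 2.40 h) | 0.240 M | a stirred flask in which substrate is dosed at a steady rate over 2.40 h without added volume, worked up at 3.0 h | 3.0 h |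
| ash | 0.20 M | 0.240 M | one stirred flow tank at steady state, fed with the mixture as stated, mean residence time 3.0 h |  |

* order of the set-ups by the amount of target at the outlet or at the end, in percent of the substrate put in, highest first (elm / cedar / oak / ash)
* amount of target at the outlet or at the end, in percent of the substrate put in, elm
* amount of target at the outlet or at the end, in percent of the substrate put in, cedar
* amount of target at the outlet or at the end, in percent of the substrate put in, oak
* amount of target at the outlet or at the end, in percent of the substrate put in, ash

- a species is counted by the substrate in it: one idle adduct counts as two
- amounts and yields of target count idle adduct too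
- the stated concentrations are those of everything mixed, before any reaction; amounts are the same in each set-up
- the feed brings no volume worth counting
- in an amount of target, one idle adduct counts as one target
- run time (cedar): 3.0 h

Compare the two routes at one moment. Both use substrate and partner, so the fast route over the slow one equals x, the released group's share of the substrate charge, over the crossover share of this autocatalysis:

x* = 0.063 L mol⁻¹ h⁻¹ / (20 L² mol⁻² h⁻¹ × 0.20 M) = 1.57%

With substrate and partner held at their charges, x then grows on one clock:

lighting time = 1 / (20 L² mol⁻² h⁻¹ × 0.20 M × 0.240 M) = 1.04 h

x = x* × (exp(substrate-weighted hours / lighting time) − 1)

My reckoning gives cedar 26.5%. Oak's steady feed counts as 1.80 h of full charge, giving 7.29%. Both figures hold substrate and partner at their charges and leave out the idle adduct, whose constant times the charge is 5.0. Both stand above the forecast's figures for these flasks.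

Turned round, a tank stays near x* with a residence time under the lighting time, where x = (τ / lighting time) × (x + x*) has a low root. Ash stands at 2.88 lighting times and elm at 28.8, so each of these tanks must balance on depleted substrate and partner.

The forecast, in which a flow tank “starts with the fast route fully on”, gives elm > ash > cedar > oak: 70.8%, 32.2%, 17% and 6.1% in that order.

The simulation gives elm > ash > cedar > oak: 70.9%, 32.3%, 16.8% and 6.32%.

Oak at 3.00 h holds 4.03 crossover shares of target, and its fast-over-slow ratio reads 4.0. Oak has not come to rest, with 89% of its substrate still unbound. Ten times the time brings oak to 89.1% of target, with 2.17% of its substrate and 25.8% of its partner left. Cedar then holds 89.7%, so the gap between the two closed flasks, 10 percentage points at 3.00 h, has nearly gone.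

In the neighbour, partner cancels from the ratio, so x* stays 1.57%. The clock stretches to 2.60 h, and the reckoning gives 1.57%. The simulation gives 1.51%.

The constants are made up; the rest is arithmetic.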